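**Strategy**

- Locants: ring B runs from C1' (allyl-bearing) to C6' (C=O); the side chain is C7 (ArCH2), C8 (CH), C9 (CH3); ring A is the guaiacyl ring. The target is (3'S,8R).
- Enabling feature: in ring B the fully substituted C3' (carrying OMe and C8) is allylic to C1' through the C1'=C2' alkene, and C1' holds the allyl group beside the C6' carbonyl. Returning the C8–C3' bond to an oxygen on C1' therefore uncovers a 6-acyloxy-6-allyl-3,4-dimethoxycyclohexa-2,4-dienone (an o-quinol ester).
- Cuts, in retrosynthetic order: C9 methyl back to a carboxyl; C8–C3' by retro-Ireland–Claisen to the C1'–O ester; the ester C–O to an o-quinol and a 3-arylpropanoyl chloride; C1'–allyl to 4,5-dimethoxy-1,2-benzoquinone and an allylboronate; the quinone to catechol.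
- Forward order: both rings are bought as arenes and no ring is built. Catechol is oxidised to the dimethoxy-o-quinone, allylated at one carbonyl (C1') and O-acylated there with the ring A propanoyl unit. The acyl chain is then transferred from the C1' oxygen to C3'; carboxyl-to-methyl reduction and desilylation finish.
- Stereochemistry: one enantioselective step, the allylboration that makes the C1' carbinol. That centre is consumed in the rearrangement, which passes its sense to C3' across the same ring face and sets C8 at the same time through ketene acetal geometry; later steps leave both centres alone.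

Key step: step 6

Assumption: the sense of induction of the allylboration catalyst on this quinone cannot be predicted with certainty; the route is written for the catalyst antipode that a pilot run shows to give the (S)-carbinol.

**Step 1**
Reactants: 1 3-(4-hydroxy-3-methoxyphenyl)propanoic acid
Product: 3 3-[3-methoxy-4-(triisopropylsilyloxy)phenyl]propanoic acid, via bis-silylated ester 2 (not isolated)
Conditions: i-Pr3SiCl (2.3 equiv), imidazole, DMF, rt; then K2CO3, THF–MeOH–H2O, rt; 1 M HCl to pH 3
Reagents that add atoms: chlorotriisopropylsilane CC(C)[Si](Cl)(C(C)C)C(C)C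
Why: Silylation of phenol and acid followed by selective solvolysis of the far more labile silyl ester is the usual protection route to an O-silylated phenolic acid, and the hindered aryl triisopropylsilyl ether should survive carbonate in aqueous methanol.

**Step 2**
Reactants: 3 3-[3-methoxy-4-(triisopropylsilyloxy)phenyl]propanoic acid
Product: 4 3-[3-methoxy-4-(triisopropylsilyloxy)phenyl]propanoyl chloride
Conditions: (COCl)2, DMF (cat.), CH2Cl2, 0 °C to rt; evaporation
Reagents that add atoms: oxalyl chloride O=C(Cl)C(=O)Cl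
Why: Acid chloride formation with oxalyl chloride under DMF catalysis is anhydrous and leaves the aryl silyl ether and the methyl ether untouched.

**Step 3**
Reactants: 5 catechol
Product: 10 4,5-dimethoxy-1,2-benzoquinone, via 1,2-benzoquinone 6 (not isolated), via 4-methoxycatechol 7 (not isolated), via 4-methoxy-1,2-benzoquinone 8 (not isolated), via 4,5-dimethoxycatechol 9 (not isolated)
Conditions: NaIO3, MeOH, rt, dark
Reagents that add atoms: methanol CO
Why: Iodate oxidation to the o-quinone followed by two rounds of conjugate addition of methanol and reoxidation (oxidative methoxylation) is an established one-pot preparation that should stop at 10, because both remaining ring CH positions then belong to vinylogous ester units.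

**Step 4**
Reactants: 10 4,5-dimethoxy-1,2-benzoquinone + 11 allylboronic acid pinacol ester
Product: 12 (S)-6-allyl-6-hydroxy-3,4-dimethoxycyclohexa-2,4-dien-1-one
Conditions: 11 (1.5 equiv), 2-[(3-tert-butyl-2-hydroxybenzyl)amino]-N,N,3-trimethylbutanamide (chiral aminophenol, 3 mol %), NaOt-Bu (5 mol %), MeOH (2 equiv), PhMe–CH2Cl2, 0 °C; pH 7 work-up, cold filtration through silica, used at once
Reagents that add atoms: none
Why: Proposed new method: the aminophenol, NaOt-Bu, MeOH and 11 should generate a chiral aminophenol-bound allylboron species that holds the quinone by an ammonium N–H···O=C hydrogen bond to one carbonyl while delivering allyl to the other through a six-membered chair array, and since the two carbonyls are homotopic only the face of attack has to be controlled, which sets the C1' carbinol centre as (S); the closest known reaction type is the aminophenol-catalysed enantioselective allylboration of isatins and activated ketones with allylB(pin), the o-quinone being a new acceptor class.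

**Step 5**
Reactants: 12 (S)-6-allyl-6-hydroxy-3,4-dimethoxycyclohexa-2,4-dien-1-one + 4 3-[3-methoxy-4-(triisopropylsilyloxy)phenyl]propanoyl chloride
Product: 13 (1S)-1-allyl-3,4-dimethoxy-6-oxocyclohexa-2,4-dien-1-yl 3-[3-methoxy-4-(triisopropylsilyloxy)phenyl]propanoate
Conditions: pyridine, 4-(dimethylamino)pyridine (0.2 equiv), CH2Cl2, −20 to 0 °C
Reagents that add atoms: none
Why: O-Acylation of the tertiary α-ketol by an acid chloride under nucleophilic catalysis is fast at low temperature, which should outrun the [4+2] dimerisation typical of o-quinols, and it does not touch the C1' stereocentre.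

**Step 6**
Reactants: 13 (1S)-1-allyl-3,4-dimethoxy-6-oxocyclohexa-2,4-dien-1-yl 3-[3-methoxy-4-(triisopropylsilyloxy)phenyl]propanoate
Product: 16 (2R)-2-[(1R)-5-allyl-1,2-dimethoxy-4-oxocyclohexa-2,5-dien-1-yl]-3-[3-methoxy-4-(triisopropylsilyloxy)phenyl]propanoic acid, via (E)-trimethylsilyl ketene acetal 14 (not isolated), via trimethylsilyl ester 15 (not isolated)
Conditions: Me3SiCl–Et3N (premixed, 5 equiv), THF, −78 °C; LiN(i-Pr)2 (commercial solution, 1.3 equiv) added dropwise; −78 to 20 °C; aqueous citric acid work-up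
Reagents that add atoms: chlorotrimethylsilane C[Si](C)(C)Cl (its silicon is held only in 14 and 15 and is lost on work-up)
Why: Proposed new method: LiN(i-Pr)2 removes a proton from the only acidic site, the ester α-CH2 (C1' is quaternary and the C6' ketone has no α-hydrogen), and the enolate is silylated as it forms, so that the (E)-silyl ketene acetal 14 should rearrange on warming by a concerted suprafacial [3,3] shift through the array O–C9–C8···C3'–C2'–C1', making the C8–C3' bond, breaking the C1'–O bond, moving the ring alkene to C1'=C2' and turning the linear 2,4-dienone into the cross-conjugated 2,5-dienone. The closest known reaction type is the Ireland–Claisen rearrangement of 2-cyclohexenyl and glycal esters, in which an oxygen-substituted alkene terminus likewise receives the carbon with 1,3-chirality transfer; the shift has not been shown on an o-quinol ester. No ring is closed, ring B being carried through unchanged. C3' is controlled by the C1' carbinol centre, because the new bond must form on the ring face that carried the ester oxygen, and C8 is controlled by the ketene acetal geometry: the (E)-acetal in a chair array, and equally any minor (Z)-acetal in a boat array, keep the ArCH2 group of C8 outside the flat ring and lead to the same (R,R)-acid 16. The step needs chemoselective enolisation, a single [3,3] pathway and one C8 epimer; trapping the enolate as it forms should prevent its five-membered aldol closure onto C6' and loss of a ketene, and the donor methoxy group on C3' together with the C1'–O bond α to a ketone should let the shift run below room temperature, under the threshold for the Cope shift of the C1' allyl group.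

**Step 7**
Reactants: 16 (2R)-2-[(1R)-5-allyl-1,2-dimethoxy-4-oxocyclohexa-2,5-dien-1-yl]-3-[3-methoxy-4-(triisopropylsilyloxy)phenyl]propanoic acid
Product: 19 (4R)-2-allyl-4-[(2S)-1-hydroxy-3-[3-methoxy-4-(triisopropylsilyloxy)phenyl]propan-2-yl]-4,5-dimethoxycyclohexa-2,5-dien-1-one, via mixed carbonic anhydride 17 (not isolated), via aldehyde 18 (not isolated)
Conditions: i-BuOCOCl, N-methylmorpholine, THF, −15 °C; then NaBH4, H2O, −15 to 0 °C, 10 min; pH 7 buffer, used at once
Reagents that add atoms: isobutyl chloroformate CC(C)COC(Cl)=O (held only in 17)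
Why: Mixed carbonic anhydride reduction with NaBH4 passes through aldehyde 18 within minutes at low temperature, conditions under which the doubly conjugated vinylogous ester carbonyl C6', the allyl group and the silyl ether should be inert, C8 is not epimerised, and neutral work-up with immediate use avoids oxa-Michael closure of the alcohol onto C2'.

**Step 8**
Reactants: 19 (4R)-2-allyl-4-[(2S)-1-hydroxy-3-[3-methoxy-4-(triisopropylsilyloxy)phenyl]propan-2-yl]-4,5-dimethoxycyclohexa-2,5-dien-1-one
Product: 20 (4R)-2-allyl-4-[(2R)-1-iodo-3-[3-methoxy-4-(triisopropylsilyloxy)phenyl]propan-2-yl]-4,5-dimethoxycyclohexa-2,5-dien-1-one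
Conditions: PPh3, I2, imidazole, CH2Cl2, 0 °C to rt (PPh3 and I2 premixed)
Reagents that add atoms: iodine II
Why: Appel-type iodination through the alkoxyphosphonium ion substitutes only at primary C9 under nearly neutral conditions, so C8 and C3' keep their configuration (the descriptor at C8 changes by priority only).

**Step 9**
Reactants: 20 (4R)-2-allyl-4-[(2R)-1-iodo-3-[3-methoxy-4-(triisopropylsilyloxy)phenyl]propan-2-yl]-4,5-dimethoxycyclohexa-2,5-dien-1-one
Product: 21 (4S)-2-allyl-4,5-dimethoxy-4-[(2R)-1-[3-methoxy-4-(triisopropylsilyloxy)phenyl]propan-2-yl]cyclohexa-2,5-dien-1-one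
Conditions: n-Bu3SnH (1.5 equiv, 0.3 M), Et3B (0.2 equiv), air, PhMe, 0 °C
Reagents that add atoms: none
Why: Tin hydride radical dehalogenation is indifferent to the β-branching that would retard a hydride displacement, and at 0 °C with concentrated n-Bu3SnH hydrogen transfer to the C9 radical should be much faster than β-scission of the C8–C3' bond; no stereocentre takes part (the descriptor at C3' changes by priority only).

**Step 10**
Reactants: 21 (4S)-2-allyl-4,5-dimethoxy-4-[(2R)-1-[3-methoxy-4-(triisopropylsilyloxy)phenyl]propan-2-yl]cyclohexa-2,5-dien-1-one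
Product: 22 (4S)-2-allyl-4-[(2R)-1-(4-hydroxy-3-methoxyphenyl)propan-2-yl]-4,5-dimethoxycyclohexa-2,5-dien-1-one
Conditions: n-Bu4NF, AcOH, THF, 0 °C
Reagents that add atoms: none
Why: Fluoride cleavage of the aryl silyl ether (desilylation), buffered with acetic acid, should release the phenol without exposing the p-quinol ether dienone to phenoxide or strong acid.

**Compound list**

1 | 3-(4-hydroxy-3-methoxyphenyl)propanoic acid | COc1cc(CCC(=O)O)ccc1O | starting material
2 | triisopropylsilyl 3-[3-methoxy-4-(triisopropylsilyloxy)phenyl]propanoate | COc1cc(CCC(=O)O[Si](C(C)C)(C(C)C)C(C)C)ccc1O[Si](C(C)C)(C(C)C)C(C)C | intermediate (not isolated)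
3 | 3-[3-methoxy-4-(triisopropylsilyloxy)phenyl]propanoic acid | COc1cc(CCC(=O)O)ccc1O[Si](C(C)C)(C(C)C)C(C)C | intermediate
4 | 3-[3-methoxy-4-(triisopropylsilyloxy)phenyl]propanoyl chloride | COc1cc(CCC(=O)Cl)ccc1O[Si](C(C)C)(C(C)C)C(C)C | intermediate
5 | catechol | Oc1ccccc1O | starting material
6 | 1,2-benzoquinone | O=C1C=CC=CC1=O | intermediate (not isolated)
7 | 4-methoxycatechol | COc1ccc(O)c(O)c1 | intermediate (not isolated)
8 | 4-methoxy-1,2-benzoquinone | COC1=CC(=O)C(=O)C=C1 | intermediate (not isolated)
9 | 4,5-dimethoxycatechol | COc1cc(O)c(O)cc1OC | intermediate (not isolated)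
10 | 4,5-dimethoxy-1,2-benzoquinone | COC1=CC(=O)C(=O)C=C1OC | intermediate
11 | allylboronic acid pinacol ester | C=CCB1OC(C)(C)C(C)(C)O1 | starting material
12 | (S)-6-allyl-6-hydroxy-3,4-dimethoxycyclohexa-2,4-dien-1-one | C=CC[C@]1(O)C=C(OC)C(OC)=CC1=O | intermediate
13 | (1S)-1-allyl-3,4-dimethoxy-6-oxocyclohexa-2,4-dien-1-yl 3-[3-methoxy-4-(triisopropylsilyloxy)phenyl]propanoate | C=CC[C@]1(OC(=O)CCc2ccc(O[Si](C(C)C)(C(C)C)C(C)C)c(OC)c2)C=C(OC)C(OC)=CC1=O | intermediate
14 | (E)-trimethylsilyl ketene acetal of 13, (1S) at the ring carbinol carbon | C=CC[C@]1(O/C(O[Si](C)(C)C)=C\Cc2ccc(O[Si](C(C)C)(C(C)C)C(C)C)c(OC)c2)C=C(OC)C(OC)=CC1=O | intermediate (not isolated)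
15 | trimethylsilyl (2R)-2-[(1R)-5-allyl-1,2-dimethoxy-4-oxocyclohexa-2,5-dien-1-yl]-3-[3-methoxy-4-(triisopropylsilyloxy)phenyl]propanoate | C=CCC1=C[C@@](OC)([C@H](C(=O)O[Si](C)(C)C)Cc2ccc(O[Si](C(C)C)(C(C)C)C(C)C)c(OC)c2)C(OC)=CC1=O | intermediate (not isolated)
16 | (2R)-2-[(1R)-5-allyl-1,2-dimethoxy-4-oxocyclohexa-2,5-dien-1-yl]-3-[3-methoxy-4-(triisopropylsilyloxy)phenyl]propanoic acid | C=CCC1=C[C@@](OC)([C@H](C(=O)O)Cc2ccc(O[Si](C(C)C)(C(C)C)C(C)C)c(OC)c2)C(OC)=CC1=O | intermediate
17 | mixed anhydride of 16 with isobutyl hydrogen carbonate, (2R,1R) | C=CCC1=C[C@@](OC)([C@H](C(=O)OC(=O)OCC(C)C)Cc2ccc(O[Si](C(C)C)(C(C)C)C(C)C)c(OC)c2)C(OC)=CC1=O | intermediate (not isolated)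
18 | (2R)-2-[(1R)-5-allyl-1,2-dimethoxy-4-oxocyclohexa-2,5-dien-1-yl]-3-[3-methoxy-4-(triisopropylsilyloxy)phenyl]propanal | C=CCC1=C[C@@](OC)([C@H](C=O)Cc2ccc(O[Si](C(C)C)(C(C)C)C(C)C)c(OC)c2)C(OC)=CC1=O | intermediate (not isolated)
19 | (4R)-2-allyl-4-[(2S)-1-hydroxy-3-[3-methoxy-4-(triisopropylsilyloxy)phenyl]propan-2-yl]-4,5-dimethoxycyclohexa-2,5-dien-1-one | C=CCC1=C[C@@](OC)([C@H](CO)Cc2ccc(O[Si](C(C)C)(C(C)C)C(C)C)c(OC)c2)C(OC)=CC1=O | intermediate
20 | (4R)-2-allyl-4-[(2R)-1-iodo-3-[3-methoxy-4-(triisopropylsilyloxy)phenyl]propan-2-yl]-4,5-dimethoxycyclohexa-2,5-dien-1-one | C=CCC1=C[C@@](OC)([C@H](CI)Cc2ccc(O[Si](C(C)C)(C(C)C)C(C)C)c(OC)c2)C(OC)=CC1=O | intermediate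
21 | (4S)-2-allyl-4,5-dimethoxy-4-[(2R)-1-[3-methoxy-4-(triisopropylsilyloxy)phenyl]propan-2-yl]cyclohexa-2,5-dien-1-one | C=CCC1=C[C@@](OC)([C@H](C)Cc2ccc(O[Si](C(C)C)(C(C)C)C(C)C)c(OC)c2)C(OC)=CC1=O | intermediate
22 | (4S)-2-allyl-4-[(2R)-1-(4-hydroxy-3-methoxyphenyl)propan-2-yl]-4,5-dimethoxycyclohexa-2,5-dien-1-one (CNP0370214.1) | C=CCC1=C[C@@](OC)([C@H](C)Cc2ccc(O)c(OC)c2)C(OC)=CC1=O | target

**Step count and risks**

Total step count: 10. Longest linear sequence: 8 steps (catechol 5 to 22 through steps 3 to 10; the branch from acid 1 through steps 1, 2 and 5 to 10 is equally long).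

Steps most likely to fail:

1. Step 4 (enantioselective allylboration of the quinone). The uncatalysed addition of the allylboronate to the very electrophilic quinone, or conjugate substitution and redox side reactions of the quinone under the basic co-catalyst, may outrun the catalysed pathway, giving poor facial selectivity or unproductive consumption of the quinone. The fallback uses known chemistry, sets out from quinone 10 and returns at ester 13. A Barbier allylation of 10 with indium powder (In) and allyl bromide in THF–H2O at 0 °C, a 1,2-addition of the kind established for quinones, would give racemic 6-allyl-6-hydroxy-3,4-dimethoxycyclohexa-2,4-dien-1-one F1. This would be acylated at once with acid chloride 4 (pyridine, 4-(dimethylamino)pyridine, CH2Cl2) to racemic 1-allyl-3,4-dimethoxy-6-oxocyclohexa-2,4-dien-1-yl 3-[3-methoxy-4-(triisopropylsilyloxy)phenyl]propanoate F2, a storable ester. Its enantiomers would be separated by preparative HPLC on a cellulose tris(3,5-dimethylphenylcarbamate) phase; the (S)-enantiomer is 13.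

2. Step 6 (Ireland–Claisen transposition). Before it is silylated the lithium enolate may close onto the neighbouring C6' carbonyl or fragment to a ketene and the o-quinol alkoxide, or chair and boat arrays may compete for one ketene acetal geometry so that C8 selectivity is lost. The fallback uses known chemistry, sets out from acid 3 and returns at acid 16; it makes the C8–C3' bond by 1,2-addition of a lithium ester enolate to a quinone carbonyl and gives up stereocontrol.
   - Acid 3 would be esterified (Me3SiCHN2, MeOH–PhMe) to methyl 3-[3-methoxy-4-(triisopropylsilyloxy)phenyl]propanoate F3.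
   - Ring B would be prepared separately from commercial 3,4-dimethoxyphenol: O-allylation (allyl bromide, K2CO3, acetone) to 4-(allyloxy)-1,2-dimethoxybenzene F4, aromatic Claisen rearrangement (N,N-diethylaniline, 190 °C) to 2-allyl-4,5-dimethoxyphenol F5, and oxidative demethylation with (NH4)2Ce(NO3)6 (MeCN–H2O, 0 °C) to 2-allyl-5-methoxy-1,4-benzoquinone F6.
   - The lithium enolate of F3 (LiN(i-Pr)2, THF, −78 °C) should add to the C3' carbonyl of F6, the C6' carbonyl being a deactivated vinylogous ester, to give methyl 2-(5-allyl-1-hydroxy-2-methoxy-4-oxocyclohexa-2,5-dien-1-yl)-3-[3-methoxy-4-(triisopropylsilyloxy)phenyl]propanoate F7.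
   - The tertiary alcohol would be methylated (MeOTf, 2,6-di-tert-butyl-4-methylpyridine, CH2Cl2) to methyl 2-(5-allyl-1,2-dimethoxy-4-oxocyclohexa-2,5-dien-1-yl)-3-[3-methoxy-4-(triisopropylsilyloxy)phenyl]propanoate F8, expected as a mixture of four stereoisomers.
   - Chromatography on silica and then on a chiral phase would isolate methyl (2R)-2-[(1R)-5-allyl-1,2-dimethoxy-4-oxocyclohexa-2,5-dien-1-yl]-3-[3-methoxy-4-(triisopropylsilyloxy)phenyl]propanoate F9, whose ester would be cleaved with Me3SnOH (1,2-dichloroethane, 70 °C) to acid 16.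

3. Step 9 (radical removal of iodine). The primary C9 radical may undergo β-scission of the C8–C3' bond, or stannyl radicals may add to the dienone oxygen; either event aromatises ring B with loss of the side chain or of methoxide. The fallback sets out from alcohol 19 and returns at 21, removing the oxygen at the aldehyde level without a halide or tin. Dess–Martin oxidation of 19 (NaHCO3, CH2Cl2, 0 °C) would give aldehyde 18 of the compound list. Condensation with 4-methylbenzenesulfonohydrazide (EtOH, rt) would give N'-[(1E,2S)-2-[(1R)-5-allyl-1,2-dimethoxy-4-oxocyclohexa-2,5-dien-1-yl]-3-[3-methoxy-4-(triisopropylsilyloxy)phenyl]propylidene]-4-methylbenzenesulfonohydrazide F10. Reduction of the C=N bond with catecholborane (CHCl3, 0 °C) and hydrolysis would give N'-[(2S)-2-[(1R)-5-allyl-1,2-dimethoxy-4-oxocyclohexa-2,5-dien-1-yl]-3-[3-methoxy-4-(triisopropylsilyloxy)phenyl]propyl]-4-methylbenzenesulfonohydrazide F11. Warming with NaOAc·3H2O should expel sulfinate to give (4R)-2-allyl-4-[(2S)-1-diazenyl-3-[3-methoxy-4-(triisopropylsilyloxy)phenyl]propan-2-yl]-4,5-dimethoxycyclohexa-2,5-dien-1-one F12, which loses dinitrogen to leave the C9 methyl group of 21.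

**Further compounds**

F1 | step 4 | racemic 6-allyl-6-hydroxy-3,4-dimethoxycyclohexa-2,4-dien-1-one | C=CCC1(O)C=C(OC)C(OC)=CC1=O
F2 | step 4 | racemic 1-allyl-3,4-dimethoxy-6-oxocyclohexa-2,4-dien-1-yl 3-[3-methoxy-4-(triisopropylsilyloxy)phenyl]propanoate | C=CCC1(OC(=O)CCc2ccc(O[Si](C(C)C)(C(C)C)C(C)C)c(OC)c2)C=C(OC)C(OC)=CC1=O
F3 | step 6 | methyl 3-[3-methoxy-4-(triisopropylsilyloxy)phenyl]propanoate | COC(=O)CCc1ccc(O[Si](C(C)C)(C(C)C)C(C)C)c(OC)c1
F4 | step 6 | 4-(allyloxy)-1,2-dimethoxybenzene | C=CCOc1ccc(OC)c(OC)c1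
F5 | step 6 | 2-allyl-4,5-dimethoxyphenol | C=CCc1cc(OC)c(OC)cc1O
F6 | step 6 | 2-allyl-5-methoxy-1,4-benzoquinone | C=CCC1=CC(=O)C(OC)=CC1=O
F7 | step 6 | methyl 2-(5-allyl-1-hydroxy-2-methoxy-4-oxocyclohexa-2,5-dien-1-yl)-3-[3-methoxy-4-(triisopropylsilyloxy)phenyl]propanoate (stereoisomer mixture) | C=CCC1=CC(O)(C(C(=O)OC)Cc2ccc(O[Si](C(C)C)(C(C)C)C(C)C)c(OC)c2)C(OC)=CC1=O
F8 | step 6 | methyl 2-(5-allyl-1,2-dimethoxy-4-oxocyclohexa-2,5-dien-1-yl)-3-[3-methoxy-4-(triisopropylsilyloxy)phenyl]propanoate (mixture of four stereoisomers) | C=CCC1=CC(OC)(C(C(=O)OC)Cc2ccc(O[Si](C(C)C)(C(C)C)C(C)C)c(OC)c2)C(OC)=CC1=O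
F9 | step 6 | methyl (2R)-2-[(1R)-5-allyl-1,2-dimethoxy-4-oxocyclohexa-2,5-dien-1-yl]-3-[3-methoxy-4-(triisopropylsilyloxy)phenyl]propanoate | C=CCC1=C[C@@](OC)([C@H](C(=O)OC)Cc2ccc(O[Si](C(C)C)(C(C)C)C(C)C)c(OC)c2)C(OC)=CC1=O
F10 | step 9 | N'-[(1E,2S)-2-[(1R)-5-allyl-1,2-dimethoxy-4-oxocyclohexa-2,5-dien-1-yl]-3-[3-methoxy-4-(triisopropylsilyloxy)phenyl]propylidene]-4-methylbenzenesulfonohydrazide | C=CCC1=C[C@@](OC)([C@H](/C=N/NS(=O)(=O)c3ccc(C)cc3)Cc2ccc(O[Si](C(C)C)(C(C)C)C(C)C)c(OC)c2)C(OC)=CC1=O
F11 | step 9 | N'-[(2S)-2-[(1R)-5-allyl-1,2-dimethoxy-4-oxocyclohexa-2,5-dien-1-yl]-3-[3-methoxy-4-(triisopropylsilyloxy)phenyl]propyl]-4-methylbenzenesulfonohydrazide | C=CCC1=C[C@@](OC)([C@H](CNNS(=O)(=O)c3ccc(C)cc3)Cc2ccc(O[Si](C(C)C)(C(C)C)C(C)C)c(OC)c2)C(OC)=CC1=O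
F12 | step 9 | (4R)-2-allyl-4-[(2S)-1-diazenyl-3-[3-methoxy-4-(triisopropylsilyloxy)phenyl]propan-2-yl]-4,5-dimethoxycyclohexa-2,5-dien-1-one | C=CCC1=C[C@@](OC)([C@H](CN=N)Cc2ccc(O[Si](C(C)C)(C(C)C)C(C)C)c(OC)c2)C(OC)=CC1=O
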